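**Retrosynthetic overview**
- The target is an unsymmetrical diaryl ether built from two 4-methoxythymol units, joined by an aryl C–O bond ortho to the free OH. No ring is formed in the route; both benzene rings come from thymol.
- Key disconnection: that aryl C–O bond, giving 4-methoxythymol (oxygen partner) and 6-bromo-4-methoxythymol (carbon partner), coupled without protecting groups by a radical-chain displacement of bromide.
- 6-Bromo-4-methoxythymol comes from 4-methoxythymol by ortho-bromination.
- 4-Methoxythymol comes from thymol by para-bromination and copper-catalysed methoxylation (a second C–O bond formation).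

Assumption: the target has no stereocentre and its diaryl ether axis rotates freely, so it is achiral and no stereocontrol is needed.

**Step 1**
Reactants: 1 thymol (2-isopropyl-5-methylphenol)
Product: 2 4-bromothymol (4-bromo-2-isopropyl-5-methylphenol)
Conditions: NBS (1.0 equiv), MeCN, 0 °C to rt
Reagents that add atoms: N-bromosuccinimide, O=C1CCC(=O)N1Br
Why: Electrophilic aromatic bromination in which the hydroxyl group directs para, the established regiochemistry for thymol; no stereocentre is formed.

**Step 2**
Reactants: 2 4-bromothymol
Product: 3 4-methoxythymol (2-isopropyl-4-methoxy-5-methylphenol)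
Conditions: NaOMe (5 equiv, 25% in MeOH), CuBr (10 mol%), DMF, 110 °C, N2; then aq HCl
Reagents that add atoms: sodium methoxide, C[O-].[Na+]
Why: Copper(I)-catalysed Ullmann-type methanolysis of an aryl bromide, a reaction class used on unprotected bromophenols, replaces Br by OMe at the same carbon, so the regiochemistry is fixed by step 1.

**Step 3**
Reactants: 3 4-methoxythymol
Product: 4 6-bromo-4-methoxythymol (2-bromo-6-isopropyl-4-methoxy-3-methylphenol)
Conditions: NBS (1.0 equiv), CH2Cl2, −40 to 0 °C, dark
Reagents that add atoms: N-bromosuccinimide, O=C1CCC(=O)N1Br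
Why: Electrophilic aromatic bromination directed ortho by the free hydroxyl group, where C6 (ortho to OH, next to methyl) is both more activated and less hindered than C3 (ortho to OMe, next to isopropyl), as in the known conversion of 4-methoxyphenol into 2-bromo-4-methoxyphenol.

**Step 4**
Reactants: 3 4-methoxythymol (2.5 equiv, excess recovered); 4 6-bromo-4-methoxythymol (1.0 equiv)
Product: 8 6-isopropyl-2-(2-isopropyl-4-methoxy-5-methylphenoxy)-4-methoxy-3-methylphenol, via 4-methoxythymyloxyl radical 5 (not isolated), via ipso-adduct radical anion 6 (not isolated), via product aryloxyl radical 7 (not isolated)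
Conditions: K2CO3 (4 equiv), Ag2O (5 mol%, initiator), degassed DMSO, 45 °C, Ar, 4 added over 6 h; then aq NH4Cl
Reagents that add atoms: none
Why: Proposed new method: a redox-neutral radical-chain displacement of an ortho bromide by an aryloxide, in which the catalytic one-electron oxidant converts deprotonated 3 into aryloxyl radical 5, whose oxygen adds to the bromine-bearing carbon of deprotonated 4 to give radical anion 6, which expels bromide and aromatises to aryloxyl radical 7, which is reduced by excess deprotonated 3 to the product phenoxide while regenerating 5; C–C coupling is disfavoured because carbon attack at the ipso position would join two heavily hindered centres and because dehydrogenative dimerisation cannot turn over without stoichiometric oxidant; the closest known reaction type is the oxidant-initiated halide-displacement polymerisation of 4-bromo-2,6-dimethylphenoxide and 2,4,6-tribromophenoxide to poly(phenylene oxide)s (Staffin–Price/Hunter type, SRN1-like), which has not been shown as a discrete cross-coupling at an ortho C–Br bond; no stereocentre survives.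

**Compound list**
1 | thymol (2-isopropyl-5-methylphenol) | Cc1ccc(C(C)C)c(O)c1 | starting material
2 | 4-bromothymol (4-bromo-2-isopropyl-5-methylphenol) | Cc1cc(O)c(C(C)C)cc1Br | intermediate
3 | 4-methoxythymol (2-isopropyl-4-methoxy-5-methylphenol) | COc1cc(C(C)C)c(O)cc1C | intermediate
4 | 6-bromo-4-methoxythymol (2-bromo-6-isopropyl-4-methoxy-3-methylphenol) | COc1cc(C(C)C)c(O)c(Br)c1C | intermediate
5 | 4-methoxythymyloxyl radical (2-isopropyl-4-methoxy-5-methylphenoxyl, oxygen-centred radical of 3) | COc1cc(C(C)C)c([O])cc1C | intermediate
6 | ipso-adduct radical anion (radical anion of 6-bromo-2-isopropyl-6-(2-isopropyl-4-methoxy-5-methylphenoxy)-4-methoxy-5-methylcyclohexa-2,4-dien-1-one; racemic at the transient sp3 carbon, which is lost on bromide expulsion) | [O-]C1=C(C(C)C)C=C(OC)[C](C)C1(Br)Oc1cc(C)c(OC)cc1C(C)C | intermediate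
7 | product aryloxyl radical (oxygen-centred radical of 8) | COc1cc(C(C)C)c(Oc2c(C)c(OC)cc(C(C)C)c2[O])cc1C | intermediate
8 | 6-isopropyl-2-(2-isopropyl-4-methoxy-5-methylphenoxy)-4-methoxy-3-methylphenol (achiral) | COc1cc(C(C)C)c(Oc2c(C)c(OC)cc(C(C)C)c2O)cc1C | target

**Total step count:** 4
**Longest linear sequence:** 4 (steps 1 to 4; compound 3 enters step 4 a second time as the coupling partner)

**Steps most likely to fail**

Step 4 (the proposed new coupling). The risks are self-condensation of 4 to oligomers, carbon attack giving the isomeric 2,2'-biphenol, or a chain too short to turn over. The fallback uses known chemistry, sets out from 4 (with 3 as partner) and comes back at 8. Benzylation of 4 (BnBr, K2CO3, DMF) gives 1-(benzyloxy)-2-bromo-6-isopropyl-4-methoxy-3-methylbenzene F1. Palladium-catalysed diaryl ether coupling of F1 with 3 (Pd(OAc)2, tBuXPhos, K3PO4, toluene, 100 °C) gives 2-(benzyloxy)-1-isopropyl-3-(2-isopropyl-4-methoxy-5-methylphenoxy)-5-methoxy-4-methylbenzene F2. Hydrogenolysis (H2, Pd/C, EtOAc) then gives 8.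

Step 2 (copper-catalysed methoxylation of an unprotected, electron-rich bromophenol). The risks are slow conversion, hydrodebromination back to thymol, or air oxidation of the product to thymoquinone. The fallback sets out from 1 and comes back at 3, avoiding the aryl bromide altogether. Oxidative dearomatisation of thymol with PhI(OAc)2 (2.2 equiv) in MeOH at 0 °C gives the quinone monoketal 4,4-dimethoxy-2-isopropyl-5-methylcyclohexa-2,5-dien-1-one F3. Reductive aromatisation with zinc dust in AcOH/THF gives 3.

Step 3 (bromination of a very electron-rich 4-methoxyphenol). The risks are oxidation to thymoquinone by NBS or some bromination at C3. The fallback sets out from 3 and comes back at 4, replacing electrophilic substitution by directed metalation. MOM protection (MOMCl, iPr2NEt, CH2Cl2) gives 2-isopropyl-4-methoxy-1-(methoxymethoxy)-5-methylbenzene F4. Directed ortho-lithiation (n-BuLi, TMEDA, THF, 0 °C) and quench with 1,2-dibromotetrachloroethane gives 2-bromo-6-isopropyl-4-methoxy-1-(methoxymethoxy)-3-methylbenzene F5. Cleavage with HCl in MeOH gives 4.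

**Further compounds**
F1 | step 4 | 1-(benzyloxy)-2-bromo-6-isopropyl-4-methoxy-3-methylbenzene | COc1cc(C(C)C)c(OCc2ccccc2)c(Br)c1C
F2 | step 4 | 2-(benzyloxy)-1-isopropyl-3-(2-isopropyl-4-methoxy-5-methylphenoxy)-5-methoxy-4-methylbenzene | COc1cc(C(C)C)c(Oc2c(C)c(OC)cc(C(C)C)c2OCc2ccccc2)cc1C
F3 | step 2 | 4,4-dimethoxy-2-isopropyl-5-methylcyclohexa-2,5-dien-1-one | COC1(OC)C=C(C(C)C)C(=O)C=C1C
F4 | step 3 | 2-isopropyl-4-methoxy-1-(methoxymethoxy)-5-methylbenzene | COCOc1cc(C)c(OC)cc1C(C)C
F5 | step 3 | 2-bromo-6-isopropyl-4-methoxy-1-(methoxymethoxy)-3-methylbenzene | COCOc1c(Br)c(C)c(OC)cc1C(C)C
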